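**Strategy.** The imidazole ring of naamidine B is cut at N3–C4 and at the CH2–aryl bond of the C4 4-methoxybenzyl group, so that C4 and its benzylic carbon become the two carbons of a terminal alkyne. A palladium-catalysed carboamination of a racemic N-methyl-N-propargyl-N'-tosylguanidine, which already carries the O-benzyl-protected isovanillyl group on its propargylic carbon (the future C5), with 4-methoxyphenyl triflate closes the ring, attaches the anisyl group and aromatises in one operation. The propargylic amine comes from alkylation of a silylated propargylamine ketimine; after the key step, a single reductive deprotection and a late condensation with silylated 1-methylparabanic acid finish the synthesis.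

Key step: step 6

Remark: the target has no stereocentre; the only stereocentre on the route (the propargylic carbon of 6–12) is carried as the racemate and is erased when the imidazole aromatises.
Remark: compounds 1, 3, 4, 10, 13 and 17 are taken as catalogue chemicals.
Remark: the tosyl and benzyl groups are removed together before the parabanic acid unit is attached, because arene radical anions cleave aryl benzyl ethers about as readily as sulfonamides and the dehydrohydantoin should not see reducing conditions.

Step 1
Reactants: 1 3-benzyloxy-4-methoxybenzyl alcohol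
Product: 2 3-benzyloxy-4-methoxybenzyl bromide
Conditions: PBr3 (0.4 equiv), Et2O, 0 °C
Reagents that add atoms: phosphorus tribromide BrP(Br)Br
Why: A primary benzylic alcohol is converted into the bromide by PBr3 through SN2 displacement of the intermediate phosphite ester, and the aryl benzyl and methyl ethers are inert at 0 °C.

Step 2
Reactants: 3 benzophenone imine; 4 3-bromo-1-(trimethylsilyl)prop-1-yne
Product: 5 N-(diphenylmethylidene)-3-(trimethylsilyl)prop-2-yn-1-amine
Conditions: K2CO3, MeCN, 60 °C
Reagents that add atoms: none
Why: The imine nitrogen is alkylated by the reactive propargylic bromide (SN2 N-alkylation of benzophenone imine), the hindered N-alkyl ketimine should not react a second time, and the silyl cap removes the acetylenic C–H before the anion chemistry of step 3.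

Step 3
Reactants: 5 N-(diphenylmethylidene)-3-(trimethylsilyl)prop-2-yn-1-amine; 2 3-benzyloxy-4-methoxybenzyl bromide
Product: 6 racemic N-(diphenylmethylidene)-1-(3-benzyloxy-4-methoxyphenyl)-4-(trimethylsilyl)but-3-yn-2-amine
Conditions: LDA (1.05 equiv), THF, −78 °C; then 2, −78 → 0 °C
Reagents that add atoms: none
Why: Deprotonation gives a 2-azaallyl/propargyl anion that should be benzylated at the propargylic carbon because the diphenyl-substituted and silyl-substituted termini are shielded (ketimine alkylation of the O'Donnell type), and the new stereocentre is deliberately formed without control as the racemate.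

Step 4
Reactants: 6 racemic N-(diphenylmethylidene)-1-(3-benzyloxy-4-methoxyphenyl)-4-(trimethylsilyl)but-3-yn-2-amine
Product: 9 racemic 1-(3-benzyloxy-4-methoxyphenyl)-N-methylbut-3-yn-2-amine, via N-methyliminium triflate 7 (not isolated), via C-silylated N-methylamine 8 (not isolated)
Conditions: MeOTf (1.2 equiv), CH2Cl2, 0 °C → rt; concentrate; then MeOH/H2O, rt; then K2CO3, rt
Reagents that add atoms: methyl trifluoromethanesulfonate COS(=O)(=O)C(F)(F)F
Why: Methylation of the ketimine nitrogen followed by hydrolysis of the iminium ion (Decker–Forster mono-N-methylation) should release the secondary amine without any over-methylation, and K2CO3 in methanol then protodesilylates the alkyne.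

Step 5
Reactants: 9 racemic 1-(3-benzyloxy-4-methoxyphenyl)-N-methylbut-3-yn-2-amine; 10 dimethyl N-tosylcarbonimidodithioate
Product: 12 racemic N-[1-(3-benzyloxy-4-methoxyphenyl)but-3-yn-2-yl]-N-methyl-N'-tosylguanidine, via S-methyl isothiourea 11 (not isolated)
Conditions: MeCN, 80 °C; then NH3 (7 M in MeOH), sealed tube, 80 °C
Reagents that add atoms: ammonia N
Why: Two successive addition–elimination reactions at the electron-poor imidocarbonate carbon, first by the secondary amine and then by ammonia, are the usual two-stage guanylation with N-sulfonyl dithioimidocarbonates, and no alkynophilic metal is present.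

Step 6
Reactants: 12 racemic N-[1-(3-benzyloxy-4-methoxyphenyl)but-3-yn-2-yl]-N-methyl-N'-tosylguanidine; 13 4-methoxyphenyl trifluoromethanesulfonate
Product: 15 N-[5-(3-benzyloxy-4-methoxybenzyl)-4-(4-methoxybenzyl)-1-methyl-1H-imidazol-2-yl]-4-methylbenzenesulfonamide, via (E)-benzylidene cyclic guanidine 14 (not isolated)
Conditions: Pd(OAc)2 (4 mol %), RuPhos (8 mol %), LiOtBu (2.4 equiv), 13 (2 equiv), PhCF3, 100 °C
Reagents that add atoms: none
Why: Oxidative addition of 13 to Pd(0)/RuPhos gives a cationic arylpalladium(II) species that π-binds the terminal alkyne of the lithium guanidinate of 12; outer-sphere (anti) attack of a guanidine nitrogen on the internal alkyne carbon and C(sp2)–C(aryl) reductive elimination give the exocyclic alkene 14, and tert-butoxide then moves the single C5–H to the benzylic carbon, which aromatises the ring to 15. The closest known reaction type is the Pd-catalysed alkyne carboamination of N-propargyl-N'-tosylguanidines with aryl triflates to 2-aminoimidazoles, and the substituent on the propargylic carbon is the only difference. The imidazole ring closes in a 5-exo-dig mode at N3–C4. No stereocentre is created, since the racemic propargylic centre becomes the sp2 carbon C5 and the alkene geometry of 14 disappears on isomerisation. The step needs 5-exo closure to beat 6-endo closure, and carboamination to beat copper-free arylation of the acetylenic C–H, plain hydroamination and propargyl-to-allene isomerisation; the three-atom N–C–C tether, the unhindered alkyne terminus that accepts the aryl group, the non-coordinating triflate (a cationic Pd that activates the π-bond) and the excess of 13 should secure this. Ring closure through either guanidine nitrogen leads to the same amine after step 7.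

Step 7
Reactants: 15 N-[5-(3-benzyloxy-4-methoxybenzyl)-4-(4-methoxybenzyl)-1-methyl-1H-imidazol-2-yl]-4-methylbenzenesulfonamide
Product: 16 2-amino-5-(3-hydroxy-4-methoxybenzyl)-4-(4-methoxybenzyl)-1-methylimidazole
Conditions: Li naphthalenide (8 equiv), THF, −78 → −20 °C; sat. aq. NH4Cl
Reagents that add atoms: none
Why: Single-electron transfer from the arene radical anion should cleave the sulfonamide N–S bond (to sulfinate) and the aryl O–CH2Ph bond (to phenoxide and toluene) in one operation, while aryl methyl ethers and the imidazole are not reduced at low temperature.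

Step 8
Reactants: 16 2-amino-5-(3-hydroxy-4-methoxybenzyl)-4-(4-methoxybenzyl)-1-methylimidazole; 17 1-methylparabanic acid (1-methylimidazolidine-2,4,5-trione)
Product: 20 naamidine B, via N-silylated 1-methylparabanic acid 18 (not isolated), via aryl trimethylsilyl ether of naamidine B 19 (not isolated)
Conditions: 17, BSA (3 equiv), MeCN, rt; then 16, toluene, 110 °C; aq. NH4Cl/THF work-up
Reagents that add atoms: none
Why: Silyl transfer to the C4 oxygen next to the silylated nitrogen turns that carbonyl into a leaving group, so the exocyclic amine condenses there by addition–elimination (the established condensation of 2-aminoimidazoles with silylated 1-methylparabanic acid), and the labile aryl silyl ether 19 is hydrolysed on work-up.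

**Compound list**
1 | 3-benzyloxy-4-methoxybenzyl alcohol | COc1ccc(CO)cc1OCc1ccccc1 | starting material
2 | 3-benzyloxy-4-methoxybenzyl bromide | COc1ccc(CBr)cc1OCc1ccccc1 | intermediate
3 | benzophenone imine | N=C(c1ccccc1)c1ccccc1 | starting material
4 | 3-bromo-1-(trimethylsilyl)prop-1-yne | C[Si](C)(C)C#CCBr | starting material
5 | N-(diphenylmethylidene)-3-(trimethylsilyl)prop-2-yn-1-amine | C[Si](C)(C)C#CCN=C(c1ccccc1)c1ccccc1 | intermediate
6 | racemic N-(diphenylmethylidene)-1-(3-benzyloxy-4-methoxyphenyl)-4-(trimethylsilyl)but-3-yn-2-amine | COc1ccc(CC(C#C[Si](C)(C)C)N=C(c2ccccc2)c2ccccc2)cc1OCc1ccccc1 | intermediate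
7 | racemic N-methyliminium triflate of 6 | COc1ccc(CC(C#C[Si](C)(C)C)[N+](C)=C(c2ccccc2)c2ccccc2)cc1OCc1ccccc1.[O-]S(=O)(=O)C(F)(F)F | intermediate (not isolated)
8 | racemic 1-(3-benzyloxy-4-methoxyphenyl)-N-methyl-4-(trimethylsilyl)but-3-yn-2-amine | COc1ccc(CC(C#C[Si](C)(C)C)NC)cc1OCc1ccccc1 | intermediate (not isolated)
9 | racemic 1-(3-benzyloxy-4-methoxyphenyl)-N-methylbut-3-yn-2-amine | C#CC(Cc1ccc(OC)c(OCc2ccccc2)c1)NC | intermediate
10 | dimethyl N-tosylcarbonimidodithioate | CSC(SC)=NS(=O)(=O)c1ccc(C)cc1 | starting material
11 | racemic S-methyl N-[1-(3-benzyloxy-4-methoxyphenyl)but-3-yn-2-yl]-N-methyl-N'-tosylisothiourea | C#CC(Cc1ccc(OC)c(OCc2ccccc2)c1)N(C)C(SC)=NS(=O)(=O)c1ccc(C)cc1 | intermediate (not isolated)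
12 | racemic N-[1-(3-benzyloxy-4-methoxyphenyl)but-3-yn-2-yl]-N-methyl-N'-tosylguanidine | C#CC(Cc1ccc(OC)c(OCc2ccccc2)c1)N(C)C(N)=NS(=O)(=O)c1ccc(C)cc1 | intermediate (key-step precursor)
13 | 4-methoxyphenyl trifluoromethanesulfonate | COc1ccc(OS(=O)(=O)C(F)(F)F)cc1 | starting material
14 | racemic (E)-5-(3-benzyloxy-4-methoxybenzyl)-4-(4-methoxybenzylidene)-1-methyl-2-(tosylimino)imidazolidine | COc1ccc(/C=C2/NC(=NS(=O)(=O)c3ccc(C)cc3)N(C)C2Cc2ccc(OC)c(OCc3ccccc3)c2)cc1 | intermediate (not isolated)
15 | N-[5-(3-benzyloxy-4-methoxybenzyl)-4-(4-methoxybenzyl)-1-methyl-1H-imidazol-2-yl]-4-methylbenzenesulfonamide | COc1ccc(Cc2nc(NS(=O)(=O)c3ccc(C)cc3)n(C)c2Cc2ccc(OC)c(OCc3ccccc3)c2)cc1 | intermediate (key-step product)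
16 | 2-amino-5-(3-hydroxy-4-methoxybenzyl)-4-(4-methoxybenzyl)-1-methylimidazole | COc1ccc(Cc2nc(N)n(C)c2Cc2ccc(OC)c(O)c2)cc1 | intermediate
17 | 1-methylparabanic acid (1-methylimidazolidine-2,4,5-trione) | CN1C(=O)NC(=O)C1=O | starting material
18 | 1-methyl-3-(trimethylsilyl)parabanic acid | CN1C(=O)N([Si](C)(C)C)C(=O)C1=O | intermediate (not isolated)
19 | aryl trimethylsilyl ether of naamidine B | COc1ccc(Cc2nc(NC3=NC(=O)N(C)C3=O)n(C)c2Cc2ccc(OC)c(O[Si](C)(C)C)c2)cc1 | intermediate (not isolated)
20 | naamidine B, 4-{[5-(3-hydroxy-4-methoxybenzyl)-4-(4-methoxybenzyl)-1-methyl-1H-imidazol-2-yl]amino}-1-methyl-1H-imidazole-2,5-dione | COc1ccc(Cc2nc(NC3=NC(=O)N(C)C3=O)n(C)c2Cc2ccc(OC)c(O)c2)cc1 | target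

**Step count.** Total: 8 steps. Longest linear sequence: 7 steps (step 1 or step 2, then steps 3–8).

**Steps most likely to fail**

Step 6. The terminal alkyne may be consumed by arylation of the acetylenic C–H, by cyclisation without aryl transfer, or by base-induced isomerisation to the allene before the arylpalladium species engages it. The fallback separates the two bond formations. It sets out from 12: Sonogashira coupling with 4-iodoanisole (PdCl2(PPh3)2, CuI, Et3N, THF, rt) should give racemic N-[1-(3-benzyloxy-4-methoxyphenyl)-4-(4-methoxyphenyl)but-3-yn-2-yl]-N-methyl-N'-tosylguanidine F1. Silver(I)-catalysed 5-exo-dig hydroamination (AgOAc, MeCN) should then give the racemic (Z)-benzylidene cyclic guanidine F2. Treatment with DBU or LiOtBu in warm toluene should shift the C5–H and aromatise it; the fallback comes back to the route at 15.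

Step 4. Methylation of the hindered ketimine nitrogen may be slow, so that the methylating agent is lost to adventitious hydrolysis or the imine is cleaved before it is alkylated, giving primary amine. The fallback builds the N-methyl group on a sulfonamide instead. It sets out from 6: hydrolysis with aqueous citric acid in THF should give racemic 1-(3-benzyloxy-4-methoxyphenyl)-4-(trimethylsilyl)but-3-yn-2-amine F3. 2-Nitrobenzenesulfonyl chloride and Et3N in CH2Cl2 should give the racemic nosylamide F4, and MeI with K2CO3 in DMF the racemic N-methyl nosylamide F5. Thiophenol and K2CO3 in MeCN, followed by methanol in the same pot, should remove the nosyl group (Fukuyama) and the C-silyl group; the fallback comes back to the route at 9.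

Step 7. Electron transfer may stop after the sulfonamide has been cleaved, leaving the benzyl ether partly intact, or an excess of reductant may begin to cleave the aryl methyl ethers. The fallback removes the two groups by different mechanisms. It sets out from 15: hydrogenolysis (H2, Pd/C, EtOAc/MeOH, rt) should give N-[5-(3-hydroxy-4-methoxybenzyl)-4-(4-methoxybenzyl)-1-methyl-1H-imidazol-2-yl]-4-methylbenzenesulfonamide F6. SmI2 with Et3N and water in THF at rt should then cleave the N–S bond; the fallback comes back to the route at 16.

**Further compounds**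
F1 | step 6 | racemic N-[1-(3-benzyloxy-4-methoxyphenyl)-4-(4-methoxyphenyl)but-3-yn-2-yl]-N-methyl-N'-tosylguanidine | COc1ccc(C#CC(Cc2ccc(OC)c(OCc3ccccc3)c2)N(C)C(N)=NS(=O)(=O)c2ccc(C)cc2)cc1
F2 | step 6 | racemic (Z)-5-(3-benzyloxy-4-methoxybenzyl)-4-(4-methoxybenzylidene)-1-methyl-2-(tosylimino)imidazolidine | COc1ccc(/C=C2\NC(=NS(=O)(=O)c3ccc(C)cc3)N(C)C2Cc2ccc(OC)c(OCc3ccccc3)c2)cc1
F3 | step 4 | racemic 1-(3-benzyloxy-4-methoxyphenyl)-4-(trimethylsilyl)but-3-yn-2-amine | COc1ccc(CC(N)C#C[Si](C)(C)C)cc1OCc1ccccc1
F4 | step 4 | racemic N-[1-(3-benzyloxy-4-methoxyphenyl)-4-(trimethylsilyl)but-3-yn-2-yl]-2-nitrobenzenesulfonamide | COc1ccc(CC(NS(=O)(=O)c2ccccc2[N+](=O)[O-])C#C[Si](C)(C)C)cc1OCc1ccccc1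
F5 | step 4 | racemic N-[1-(3-benzyloxy-4-methoxyphenyl)-4-(trimethylsilyl)but-3-yn-2-yl]-N-methyl-2-nitrobenzenesulfonamide | COc1ccc(CC(N(C)S(=O)(=O)c2ccccc2[N+](=O)[O-])C#C[Si](C)(C)C)cc1OCc1ccccc1
F6 | step 7 | N-[5-(3-hydroxy-4-methoxybenzyl)-4-(4-methoxybenzyl)-1-methyl-1H-imidazol-2-yl]-4-methylbenzenesulfonamide | COc1ccc(Cc2nc(NS(=O)(=O)c3ccc(C)cc3)n(C)c2Cc2ccc(OC)c(O)c2)cc1
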